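**Retrosynthetic overview**

1. Numbering used throughout: 11-membered ring C1–C11 with C1(=C17H2), C2(OAc), C5(Me), C8=C9(Me); cyclopentane C10–C14 (C14-Me); cyclohexene C8, C9, C10, C14, C15(OH), C16(OH); β = face of C14-Me and H10 (convex face of the cis-bicycle), α = the other face.
2. Enabling feature: inside the 11-membered ring the exocyclic methylene on C1 sits next to the oxygenated C2, so C17=C1–C2(O)–C3 is a γ,δ-unsaturated β-alkoxy acid retron once C3 carries a carboxyl. C2–C3 is therefore made by an ester-enolate Claisen shift of the 13-membered lactone C3–C(=O)–O–C17H2–C1(=C2H–OPMB), which contracts to the 11-membered carbocycle; the carboxyl is then removed and C2 is acetylated with inversion.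
3. The lactone comes from a seco acid made by B-alkyl Suzuki coupling (C7–C8) of a C8 enol triflate with the borane of methyl (S)-4-methylhex-5-enoate, which is derived from (S)-citronellene and supplies C5.
4. The cis-hydrindane comes from an achiral cyclohexa-2,5-dienone by catalytic asymmetric intramolecular Stetter desymmetrisation (C10, C14), followed by C9 methylation, β-epoxide formation and anti opening (C15, C16), enol triflate formation, and olefination with convex-face hydride delivery (C11).
5. Ring order: six-membered ring (Robinson annulation) → cyclopentane (Stetter) → 13-membered lactone (macrolactonisation) → 11-membered carbocycle by ring contraction.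

Key step: step 20

Remark (assumptions): reagents are assumed to attack the cis-fused bicycle from its convex β-face; metal enolates and alkoxides count as the reacting form of a numbered compound and carry no number; C9 in 9–10 and C3 in 27–29 are transient stereocentres and are left undefined.

Step 1
Reactants: 1 melonal (rac-2,6-dimethylhept-5-enal); 2 methyl vinyl ketone
Product: 3 rac-4-methyl-4-(4-methylpent-3-en-1-yl)cyclohex-2-en-1-one
Conditions: KOH (cat.), MeOH, 0 °C → reflux
Reagents that add atoms: none
Why: Michael addition of the α-branched aldehyde to the enone followed by intramolecular aldol condensation (Robinson annulation) gives the 4,4-disubstituted cyclohexenone, whose racemic quaternary carbon (future C14) becomes a prochiral centre in step 2.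

Step 2
Reactants: 3 rac-4-methyl-4-(4-methylpent-3-en-1-yl)cyclohex-2-en-1-one
Product: 4 4-methyl-4-(4-methylpent-3-en-1-yl)cyclohexa-2,5-dien-1-one
Conditions: DDQ, 1,4-dioxane, reflux
Reagents that add atoms: none
Why: DDQ dehydrogenation of the α′,β′-positions of the enone gives the achiral cross-conjugated dienone, the isolated side-chain alkene offering no activated hydride.

Step 3
Reactants: 4 4-methyl-4-(4-methylpent-3-en-1-yl)cyclohexa-2,5-dien-1-one
Product: 6 3-(1-methyl-4-oxocyclohexa-2,5-dien-1-yl)propanal, via secondary ozonide 5 (not isolated)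
Conditions: O3, CH2Cl2, −78 °C (Sudan Red 7B end point); then Me2S, −78 °C → rt
Reagents that add atoms: ozone [O-][O+]=O
Why: Chemoselective ozonolysis with reductive work-up, because ozone cleaves the electron-rich trisubstituted alkene far faster than the electron-poor dienone double bonds, leaving the aldehyde three carbons from the quaternary centre.

Step 4
Reactants: 6 3-(1-methyl-4-oxocyclohexa-2,5-dien-1-yl)propanal
Product: 7 cis-enedione (3aS,7aR)-7a-methyl-3a,4-dihydro-1H-indene-3,5(2H,7aH)-dione (ketones at C11 and C8; C15=C16)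
Conditions: aminoindanol-derived N-C6F5 triazolium tetrafluoroborate (cat., the enantiomer that gives 7), KHMDS (cat.), toluene, rt
Reagents that add atoms: none
Why: Asymmetric intramolecular Stetter reaction in which the carbene-derived acyl-anion equivalent adds 5-exo to one of the two enantiotopic enone β-carbons (desymmetrisation); the three-carbon tether enforces the cis ring fusion, so C10 and C14 are set together under catalyst control.

Step 5
Reactants: 7 cis-enedione
Product: 8 enone–enoate (7 with C11=O replaced by C11=CH–CO2Me; E/Z mixture)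
Conditions: (MeO)2P(O)CH2CO2Me, NaH, THF, 0 → 50 °C
Reagents that add atoms: trimethyl phosphonoacetate COC(=O)CP(=O)(OC)OC
Why: Horner–Wadsworth–Emmons olefination at the saturated cyclopentanone carbonyl (C11), which is more electrophilic than the vinylogously deactivated enone carbonyl; the alkene geometry is inconsequential.

Step 6
Reactants: 8 enone–enoate
Product: 9 C9-methyl enone–enoate (C9 epimers)
Conditions: LDA, THF, −78 °C; MeI, −78 → −30 °C
Reagents that add atoms: iodomethane CI
Why: Kinetic deprotonation at the only ketone α-CH2 (C9, α′ of the enone) gives the cross-conjugated lithium dienolate, which is C-methylated (enolate alkylation); the C9 configuration is irrelevant because C9 becomes sp2 in step 8.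

Step 7
Reactants: 9 C9-methyl enone–enoate
Product: 10 15β,16β-epoxy ketone
Conditions: t-BuOOH, DBU, CH2Cl2, 0 °C → rt
Reagents that add atoms: tert-butyl hydroperoxide CC(C)(C)OO
Why: Weitz–Scheffer nucleophilic epoxidation is confined to the enone (the β,β-disubstituted enoate is unreactive), and the peroxide is expected to add to C15 on the convex β-face, anti to the cyclopentane ring, giving the β-epoxide.

Step 8
Reactants: 10 15β,16β-epoxy ketone
Product: 11 C8 enol triflate (C8=C9) with 15β,16β-epoxide
Conditions: KHMDS, THF, −78 °C; PhNTf2, −78 → 0 °C; aq. NH4Cl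
Reagents that add atoms: N-phenylbis(trifluoromethanesulfonimide) O=S(=O)(N(c1ccccc1)S(=O)(=O)C(F)(F)F)C(F)(F)F
Why: The base removes the only remaining α-hydrogen (C9–H) and the tetrasubstituted enolate is O-triflated (enol triflate formation), which fixes the C8=C9 double bond regiospecifically.

Step 9
Reactants: 11 epoxy enol triflate
Product: 12 15β,16α-diol enol triflate
Conditions: HClO4 (cat.), THF/H2O, 0 °C → rt
Reagents that add atoms: water O
Why: Acid-catalysed epoxide hydrolysis by anti attack of water at C16 (allylic and not neopentyl, while the triflate on C8 disfavours an SN1 or SN2′ course) inverts C16 and retains C15, giving the trans diol.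

Step 10
Reactants: 12 15β,16α-diol enol triflate
Product: 13 15β,16α-bis(TBS ether) enol triflate enoate
Conditions: TBSOTf, 2,6-lutidine, CH2Cl2, 0 °C → rt
Reagents that add atoms: tert-butyldimethylsilyl trifluoromethanesulfonate CC(C)(C)[Si](C)(C)OS(=O)(=O)C(F)(F)F
Why: Silyl triflate with lutidine silylates both secondary hydroxyls, including the neopentyl C15-OH (silyl ether formation).

Step 11
Reactants: 13 bis(TBS ether) enol triflate enoate
Product: 14 saturated ester with C11α-CH2CO2Me (H11β)
Conditions: Cu(OAc)2 (cat.), 1,2-bis(diphenylphosphino)benzene (cat.), (EtO)2MeSiH, t-BuOH, toluene, rt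
Reagents that add atoms: none
Why: Copper hydride conjugate reduction of the β,β-disubstituted enoate delivers hydride to C11 from the convex β-face, so the acetate chain ends on the concave α-face, cis to C9 as in the target; the vinyl triflate is inert to CuH.

Step 12
Reactants: 14 saturated ester
Product: 15 α-formyl ester (enol form, hydroxymethylene on C1)
Conditions: LDA (2.2 equiv), THF, −78 °C; HCO2Me, −78 → 0 °C; aq. NH4Cl
Reagents that add atoms: methyl formate COC=O
Why: Crossed Claisen condensation of the ester lithium enolate with methyl formate introduces C2 at the aldehyde oxidation level, the second equivalent of base being consumed by the more acidic product.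

Step 13
Reactants: 15 α-formyl ester
Product: 16 (E)-β-(4-methoxybenzyloxy)acrylate (OPMB cis to C11)
Conditions: PMBCl, Cs2CO3, DMF, rt
Reagents that add atoms: 4-methoxybenzyl chloride COc1ccc(CCl)cc1
Why: O-Alkylation of the non-chelated caesium enolate in DMF occurs at oxygen rather than at the fully substituted carbon and gives the E enol ether usual for α-formyl esters, which is the geometry step 20 relies on.

Step 14
Reactants: 16 (E)-β-(4-methoxybenzyloxy)acrylate
Product: 17 (E)-allylic alcohol (C17H2OH on C1; C1=C2H–OPMB) with C8 triflate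
Conditions: DIBAL-H, CH2Cl2, −78 °C; Rochelle salt
Reagents that add atoms: none
Why: DIBAL-H reduces the ester to the primary allylic alcohol at low temperature without touching the enol ether, vinyl triflate or silyl ethers (ester reduction, basic work-up protects the enol ether).

Step 15
Reactants: 18 (S)-β-citronellene [(3S)-3,7-dimethylocta-1,6-diene]
Product: 20 (S)-4-methylhex-5-enal, via trisubstituted epoxide 19 (not isolated)
Conditions: m-CPBA, CH2Cl2, 0 °C; then H5IO6, THF/H2O, 0 °C
Reagents that add atoms: 3-chloroperbenzoic acid OOC(=O)c1cccc(Cl)c1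
Why: The peracid epoxidises the trisubstituted alkene in preference to the monosubstituted one and periodic acid cleaves the epoxide through the diol (oxidative cleavage); the stereocentre is untouched.

Step 16
Reactants: 20 (S)-4-methylhex-5-enal
Product: 21 methyl (S)-4-methylhex-5-enoate
Conditions: Oxone, MeOH, rt
Reagents that add atoms: methanol CO
Why: Oxidative esterification of the aldehyde through its hemiacetal, a reaction that leaves an unactivated terminal alkene untouched.

Step 17
Reactants: 21 methyl (S)-4-methylhex-5-enoate; 17 (E)-allylic alcohol triflate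
Product: 23 C7–C8 coupled hydroxy methyl ester, via B-alkyl-9-BBN borane 22 (not isolated)
Conditions: 21, 9-BBN, THF, rt; then 17, PdCl2(dppf) (cat.), AsPh3 (cat.), Cs2CO3, DMF/H2O, 50 °C
Reagents that add atoms: none
Why: Anti-Markovnikov hydroboration of the terminal alkene followed by B-alkyl Suzuki–Miyaura coupling with the enol triflate forms C7–C8 with retention of the C8=C9 position; the free hydroxyl, enol ether and ester are tolerated.

Step 18
Reactants: 23 hydroxy methyl ester
Product: 24 seco acid (hydroxy acid)
Conditions: LiOH, THF/MeOH/H2O, rt; then pH 5 phosphate buffer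
Reagents that add atoms: lithium hydroxide [Li+].[OH-]
Why: Saponification of the only ester under conditions to which the enol ether and silyl ethers are stable, with buffered acidification to avoid enol ether hydrolysis.

Step 19
Reactants: 24 seco acid
Product: 25 13-membered lactone (ring: C18(=O), O, C17, C1, C11, C10, C9, C8, C7–C3; C18 = carbonyl carbon on C3)
Conditions: 2-methyl-6-nitrobenzoic anhydride, DMAP, Et3N, CH2Cl2, rt, slow addition, high dilution
Reagents that add atoms: none
Why: Shiina macrolactonisation through the mixed anhydride closes the 13-membered lactone at the unhindered primary allylic hydroxyl.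

Step 20
Reactants: 25 13-membered lactone
Product: 28 ring-contracted acid (11-membered carbocycle with C1=C17H2, 2R-OPMB and C3-CO2H), via silyl ketene acetal 26 (not isolated), via trimethylsilyl ester 27 (not isolated)
Conditions: KHMDS, TMSCl/Et3N, THF, −78 °C; then toluene, 80 °C; then dilute aq. HCl, 0 °C
Reagents that add atoms: none
Why: Proposed new method: KHMDS/TMSCl (internal quench) converts the lactone into its O-silyl ketene acetal 26, which undergoes a [3,3]-sigmatropic Ireland–Claisen shift through the six-centre array C3=C18(OSi)–O–C17–C1=C2, so that C18, the ring oxygen and C17 leave the ring while C3–C2 forms, the 13-membered lactone contracts by two atoms to the 11-membered carbocycle, and C17 becomes the exocyclic methylene next to the new C2–O stereocentre. The closest known reactions are the Ireland–Claisen ring contraction of macrolactones with an endocyclic allylic alkene (contraction by four) and the ester-enolate Claisen rearrangement of glycal esters (C–C bond formed at an enol-ether carbon); new is the 2-alkylidene topology in which the alkene terminus C2 is exocyclic. The 11-membered ring closes through a bridged chair-like array whose positions C3 and C1 are spanned by the C4–C11 chain (formal 11-endo closure onto the exocyclic enol ether); no other ring is formed. C2 is set by the E enol ether geometry together with the face of attack: A(1,3) strain between OPMB and the C11 substituents should hold C11–H in the enol ether plane, C10 then lies on one face, and C3, tied through C4–C7 to C8 next to C10, can reach C2 only from that face, which is predicted to give 2R; C3 is a transient stereocentre erased in step 21. The step needs the shift to outrun ketene formation and elimination of the enolate and needs one enol ether face; the first is secured by in situ silylation, the second by the rigid C8=C9–C10–C11 segment of the cis-hydrindane within the ring.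

Step 21
Reactants: 28 ring-contracted acid
Product: 30 (2R)-PMB ether with C3H2, via thiohydroxamate ester 29 (not isolated)
Conditions: N-hydroxypyridine-2-thione, EDC, DMAP (cat.), CH2Cl2, rt, dark; then t-BuSH (excess), hν (visible), rt
Reagents that add atoms: none
Why: Barton reductive decarboxylation, in which the thiohydroxamate ester fragments to the C3 radical and the excess thiol reduces it faster than it can cyclise or abstract hydrogen intramolecularly, removing the auxiliary carboxyl and the C3 stereocentre.

Step 22
Reactants: 30 (2R)-PMB ether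
Product: 31 (2R)-allylic alcohol bis(TBS ether)
Conditions: DDQ, CH2Cl2/pH 7 buffer, 0 °C
Reagents that add atoms: none
Why: Oxidative cleavage of the PMB ether with DDQ frees the C2 hydroxyl while the silyl ethers and alkenes are left intact.

Step 23
Reactants: 31 (2R)-allylic alcohol
Product: 32 (2S)-acetate bis(TBS ether)
Conditions: PPh3, DIAD, AcOH, toluene, 0 °C → rt
Reagents that add atoms: acetic acid CC(=O)O
Why: Mitsunobu reaction with acetic acid displaces the activated C2 oxygen by SN2 with inversion (2R → 2S) and installs the acetate in the same operation; a C2–O bond lying near the plane of the exocyclic alkene disfavours the SN2′ path.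

Step 24
Reactants: 32 (2S)-acetate bis(TBS ether)
Product: 33 target CNP0192310.1
Conditions: HF·pyridine, THF/pyridine, 0 °C → rt
Reagents that add atoms: none
Why: Fluoride-mediated desilylation removes both TBS ethers under conditions that neither cleave nor migrate the acetate.

**Compound list**

1 | melonal (rac-2,6-dimethylhept-5-enal) | CC(C)=CCCC(C)C=O | starting material
2 | methyl vinyl ketone | CC(=O)C=C | starting material
3 | rac-4-methyl-4-(4-methylpent-3-en-1-yl)cyclohex-2-en-1-one | O=C1CCC(C)(CCC=C(C)C)C=C1 | intermediate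
4 | 4-methyl-4-(4-methylpent-3-en-1-yl)cyclohexa-2,5-dien-1-one | O=C1C=CC(C)(CCC=C(C)C)C=C1 | intermediate
5 | secondary ozonide of the side-chain alkene of 4 | CC1(C)OOC(CCC2(C)C=CC(=O)C=C2)O1 | intermediate
6 | 3-(1-methyl-4-oxocyclohexa-2,5-dien-1-yl)propanal | O=CCCC1(C)C=CC(=O)C=C1 | intermediate
7 | cis-enedione, (3aS,7aR)-7a-methyl-3a,4-dihydro-1H-indene-3,5(2H,7aH)-dione | O=C1C[C@@H]2C(=O)CC[C@]2(C)C=C1 | intermediate
8 | enone–enoate (C11=CH–CO2Me, E/Z) | O=C1C[C@@H]2C(=CC(=O)OC)CC[C@]2(C)C=C1 | intermediate
9 | C9-methyl enone–enoate (C9 epimers) | O=C1C(C)[C@@H]2C(=CC(=O)OC)CC[C@]2(C)C=C1 | intermediate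
10 | 15β,16β-epoxy ketone | O=C1C(C)[C@@H]2C(=CC(=O)OC)CC[C@]2(C)[C@H]3O[C@@H]13 | intermediate
11 | C8 enol triflate with 15β,16β-epoxide | O=S(=O)(OC1=C(C)[C@@H]2C(=CC(=O)OC)CC[C@]2(C)[C@H]3O[C@@H]13)C(F)(F)F | intermediate
12 | 15β,16α-diol enol triflate | O=S(=O)(OC1=C(C)[C@@H]2C(=CC(=O)OC)CC[C@]2(C)[C@@H](O)[C@@H]1O)C(F)(F)F | intermediate
13 | 15β,16α-bis(TBS ether) enol triflate enoate | O=S(=O)(OC1=C(C)[C@@H]2C(=CC(=O)OC)CC[C@]2(C)[C@@H](O[Si](C)(C)C(C)(C)C)[C@@H]1O[Si](C)(C)C(C)(C)C)C(F)(F)F | intermediate
14 | saturated ester, C11α-CH2CO2Me | O=S(=O)(OC1=C(C)[C@@H]2[C@H](CC(=O)OC)CC[C@]2(C)[C@@H](O[Si](C)(C)C(C)(C)C)[C@@H]1O[Si](C)(C)C(C)(C)C)C(F)(F)F | intermediate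
15 | α-formyl ester (enol form) | O=S(=O)(OC1=C(C)[C@@H]2[C@H](C(=CO)C(=O)OC)CC[C@]2(C)[C@@H](O[Si](C)(C)C(C)(C)C)[C@@H]1O[Si](C)(C)C(C)(C)C)C(F)(F)F | intermediate
16 | (E)-β-(4-methoxybenzyloxy)acrylate | O=S(=O)(OC1=C(C)[C@@H]2[C@H](/C(C(=O)OC)=C\OCc3ccc(OC)cc3)CC[C@]2(C)[C@@H](O[Si](C)(C)C(C)(C)C)[C@@H]1O[Si](C)(C)C(C)(C)C)C(F)(F)F | intermediate
17 | (E)-allylic alcohol with C8 triflate | O=S(=O)(OC1=C(C)[C@@H]2[C@H](/C(CO)=C\OCc3ccc(OC)cc3)CC[C@]2(C)[C@@H](O[Si](C)(C)C(C)(C)C)[C@@H]1O[Si](C)(C)C(C)(C)C)C(F)(F)F | intermediate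
18 | (S)-β-citronellene, (3S)-3,7-dimethylocta-1,6-diene | C=C[C@@H](C)CCC=C(C)C | starting material
19 | 6,7-epoxide of 18 | C=C[C@@H](C)CCC1OC1(C)C | intermediate
20 | (S)-4-methylhex-5-enal | C=C[C@@H](C)CCC=O | intermediate
21 | methyl (S)-4-methylhex-5-enoate | C=C[C@@H](C)CCC(=O)OC | intermediate
22 | B-alkyl-9-BBN adduct of 21 | COC(=O)CC[C@H](C)CCB1C2CCCC1CCC2 | intermediate
23 | C7–C8 coupled hydroxy methyl ester | COC(=O)CC[C@H](C)CCC1=C(C)[C@@H]2[C@H](/C(CO)=C\OCc3ccc(OC)cc3)CC[C@]2(C)[C@@H](O[Si](C)(C)C(C)(C)C)[C@@H]1O[Si](C)(C)C(C)(C)C | intermediate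
24 | seco acid | OC(=O)CC[C@H](C)CCC1=C(C)[C@@H]2[C@H](/C(CO)=C\OCc3ccc(OC)cc3)CC[C@]2(C)[C@@H](O[Si](C)(C)C(C)(C)C)[C@@H]1O[Si](C)(C)C(C)(C)C | intermediate
25 | 13-membered lactone | O=C1CC[C@H](C)CCC2=C(C)[C@@H]3[C@H](/C(CO1)=C\OCc4ccc(OC)cc4)CC[C@]3(C)[C@@H](O[Si](C)(C)C(C)(C)C)[C@@H]2O[Si](C)(C)C(C)(C)C | intermediate
26 | silyl ketene acetal of 25 | C[Si](C)(C)OC1=CC[C@H](C)CCC2=C(C)[C@@H]3[C@H](/C(CO1)=C\OCc4ccc(OC)cc4)CC[C@]3(C)[C@@H](O[Si](C)(C)C(C)(C)C)[C@@H]2O[Si](C)(C)C(C)(C)C | intermediate
27 | trimethylsilyl ester of 28 | C=C1[C@H](OCc4ccc(OC)cc4)C(C(=O)O[Si](C)(C)C)C[C@H](C)CCC2=C(C)[C@@H]3[C@H]1CC[C@]3(C)[C@@H](O[Si](C)(C)C(C)(C)C)[C@@H]2O[Si](C)(C)C(C)(C)C | intermediate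
28 | ring-contracted acid (2R-OPMB, C3-CO2H, C1=C17H2) | C=C1[C@H](OCc4ccc(OC)cc4)C(C(=O)O)C[C@H](C)CCC2=C(C)[C@@H]3[C@H]1CC[C@]3(C)[C@@H](O[Si](C)(C)C(C)(C)C)[C@@H]2O[Si](C)(C)C(C)(C)C | intermediate
29 | thiohydroxamate ester of 28 | C=C1[C@H](OCc4ccc(OC)cc4)C(C(=O)ON5C=CC=CC5=S)C[C@H](C)CCC2=C(C)[C@@H]3[C@H]1CC[C@]3(C)[C@@H](O[Si](C)(C)C(C)(C)C)[C@@H]2O[Si](C)(C)C(C)(C)C | intermediate
30 | (2R)-PMB ether, C3H2 | C=C1[C@H](OCc4ccc(OC)cc4)CC[C@H](C)CCC2=C(C)[C@@H]3[C@H]1CC[C@]3(C)[C@@H](O[Si](C)(C)C(C)(C)C)[C@@H]2O[Si](C)(C)C(C)(C)C | intermediate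
31 | (2R)-allylic alcohol bis(TBS ether) | C=C1[C@H](O)CC[C@H](C)CCC2=C(C)[C@@H]3[C@H]1CC[C@]3(C)[C@@H](O[Si](C)(C)C(C)(C)C)[C@@H]2O[Si](C)(C)C(C)(C)C | intermediate
32 | (2S)-acetate bis(TBS ether) | C=C1[C@@H](OC(C)=O)CC[C@H](C)CCC2=C(C)[C@@H]3[C@H]1CC[C@]3(C)[C@@H](O[Si](C)(C)C(C)(C)C)[C@@H]2O[Si](C)(C)C(C)(C)C | intermediate
33 | CNP0192310.1, (2S,5R,10S,11R,14S,15R,16R) in the numbering above | C=C1[C@@H](OC(C)=O)CC[C@H](C)CCC2=C(C)[C@@H]3[C@H]1CC[C@]3(C)[C@@H](O)[C@@H]2O | target

**Step count and risks**

Total: 24 steps. Longest linear sequence: 22 steps (steps 1–14 and 17–24).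

Most likely to fail:

1. Step 20 (ring-contracting Ireland–Claisen). The bridged chair transition state may be too strained, so that the ketene acetal is lost by desilylation, ketene formation or ion-pair collapse before it rearranges, or bond formation occurs on the other enol ether face. The fallback uses the ordinary open-chain rearrangement and closes the ring afterwards; it sets out from 17 and 21 and returns at 32. Saponification of 21 (LiOH) would give (S)-4-methylhex-5-enoic acid F1, which is esterified with 17 (EDC, DMAP) to the open-chain ester F2. Its Ireland–Claisen rearrangement (KHMDS, TMSCl, −78 °C → rt), the acyclic reaction of a γ-alkoxyallyl ester, should give the acid F3; without the ring the enolate is expected to add anti to the bulkier C10 and so to give the 2S ether directly. Barton decarboxylation would give the triflate F4. Hydroboration of its terminal vinyl group with 9-BBN (the 1,1-disubstituted methylene reacts much more slowly) and intramolecular B-alkyl Suzuki coupling with the C8 triflate would close the 11-membered ring to the 2S PMB ether F5. DDQ then frees the 2S alcohol F6, and plain acetylation (Ac2O, DMAP) rejoins the route at 32.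

2. Step 23 (Mitsunobu inversion). Activation of the hindered ring alcohol may be slow, or substitution may proceed by SN2′ attack at the methylene carbon or by elimination, eroding the inversion. The fallback sets out from 31 and returns at 32: the alcohol is converted (ClCH2SO2Cl, pyridine) into the chloromethanesulfonate F7, which is displaced by caesium acetate with 18-crown-6 in hot toluene, a stepwise sulfonate displacement with a naked carboxylate in place of the redox condensation.

3. Step 17 (B-alkyl Suzuki coupling). Oxidative addition and transmetalation at the tetrasubstituted triflate flanked by C9-Me and C16-OTBS may be slow, so that protodeboronation and triflate hydrolysis take over. The fallback sets out from 21 and 17 and returns at 23: hydroboration of 21 and iodinolysis of borane 22 (I2, NaOMe) would give methyl (S)-6-iodo-4-methylhexanoate F8, zinc insertion (Zn, LiCl, THF) the alkylzinc iodide F9, and Negishi coupling of excess F9 with 17 (Pd2(dba)3, dialkylbiarylphosphine ligand, THF/NMP) gives 23 under water-free, base-free conditions with a smaller nucleophile.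

Further compounds
F1 | step 20 | (S)-4-methylhex-5-enoic acid | C=C[C@@H](C)CCC(=O)O
F2 | step 20 | open-chain ester of 17 with F1 | O=S(=O)(OC1=C(C)[C@@H]2[C@H](/C(COC(=O)CC[C@H](C)C=C)=C\OCc3ccc(OC)cc3)CC[C@]2(C)[C@@H](O[Si](C)(C)C(C)(C)C)[C@@H]1O[Si](C)(C)C(C)(C)C)C(F)(F)F
F3 | step 20 | open-chain Claisen acid (2S-OPMB, C3-CO2H, terminal vinyl, C8 triflate) | O=S(=O)(OC1=C(C)[C@@H]2[C@H](C(=C)[C@@H](OCc3ccc(OC)cc3)C(C(=O)O)C[C@H](C)C=C)CC[C@]2(C)[C@@H](O[Si](C)(C)C(C)(C)C)[C@@H]1O[Si](C)(C)C(C)(C)C)C(F)(F)F
F4 | step 20 | decarboxylated open-chain triflate (2S-OPMB) | O=S(=O)(OC1=C(C)[C@@H]2[C@H](C(=C)[C@@H](OCc3ccc(OC)cc3)CC[C@H](C)C=C)CC[C@]2(C)[C@@H](O[Si](C)(C)C(C)(C)C)[C@@H]1O[Si](C)(C)C(C)(C)C)C(F)(F)F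
F5 | step 20 | (2S)-PMB ether macrocycle (C2 epimer of 30) | C=C1[C@@H](OCc4ccc(OC)cc4)CC[C@H](C)CCC2=C(C)[C@@H]3[C@H]1CC[C@]3(C)[C@@H](O[Si](C)(C)C(C)(C)C)[C@@H]2O[Si](C)(C)C(C)(C)C
F6 | step 20 | (2S)-allylic alcohol (C2 epimer of 31) | C=C1[C@@H](O)CC[C@H](C)CCC2=C(C)[C@@H]3[C@H]1CC[C@]3(C)[C@@H](O[Si](C)(C)C(C)(C)C)[C@@H]2O[Si](C)(C)C(C)(C)C
F7 | step 23 | (2R)-chloromethanesulfonate of 31 | C=C1[C@H](OS(=O)(=O)CCl)CC[C@H](C)CCC2=C(C)[C@@H]3[C@H]1CC[C@]3(C)[C@@H](O[Si](C)(C)C(C)(C)C)[C@@H]2O[Si](C)(C)C(C)(C)C
F8 | step 17 | methyl (S)-6-iodo-4-methylhexanoate | COC(=O)CC[C@H](C)CCI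
F9 | step 17 | alkylzinc iodide from F8 | COC(=O)CC[C@H](C)CC[Zn]I
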